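## Analysis of the target

Locants used for all tricyclic compounds: tricyclo[5.4.0.0^{2,8}]undecane, with C11 the enone carbonyl, C9=C10 the enone alkene (methyl on C9), C2 the methyl-bearing quaternary carbon, C3 (OH), C4 (2-methylbutanoate), C5 (angelate), C6 (CMe2) and C7 (CH).

- The skeleton is a cyclobutane C1–C2–C8–C7 bridged twice across its 1,3-positions. C1 and C8 are joined on one face by the enone C11(=O)–C10=C9(Me), giving a verbenone-type bicyclo[3.1.1]heptenone. C2 and C7 are joined on the other face by C3–C4–C5–C6, giving a bicyclo[4.1.1]octane with a seven-membered ring.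
- The four ring-fusion stereocenters C1, C2, C7 and C8 are locked together by the two bridges: the C2 methyl and the C7 hydrogen must point toward the enone bridge.
- On the seven-membered ring, the C3 hydroxyl and the C4 acyloxy group are cis, and the C4 and C5 acyloxy groups are trans. The 2-methylbutanoate adds an (R) center.
- Seen from C3–C5, C1 and C8 differ only in carrying C11(=O) or C9(Me). The two faces of the seven-membered ring are therefore related by a local mirror plane through C2, C7 and the C3–C6 bridge, and the core cannot be expected to direct the carbinol centers.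
- Sensitive groups are the angelate (Z to E isomerisation by nucleophiles and radicals), the free C3 hydroxyl cis to an ester (acyl migration), and the strained cyclobutane flanked by a ketone.
- The hard part is the cyclobutane: it is a crossed [2+2] pattern with one quaternary corner, and three vicinal oxygens must end up differently acylated.
- The feature exploited: the fifteen skeletal carbons form one unbranched farnesane chain C7–C8–C9–C10–C11–C1–C2–C3–C4–C5–C6, closed by the three bonds C1–C7, C2–C8 and C6–C7. C7 carries only H and C6, so it is the one cyclobutane carbon that can be the carbonyl carbon of a cyclobutanone, that is, the carboxyl carbon of an acyclic acid. C11 lies on the tether between that carboxyl carbon and the C1=C2 alkene, so its oxygen can serve as a temporary stereocenter before it becomes the enone carbonyl.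

## Retrosynthetic reasoning

**33 to 30 + 31 (C4–O acyl bond).** The 2-methylbutanoate is put on last. It is the ester most prone to migrate toward the cis C3 hydroxyl, and C4–OH in 30 is the less hindered and more acidic of the two hydroxyls, since C3 is flanked by quaternary C2. The forward step has to acylate once, at C4, without racemising the acyl α-center.

**30 to 29 (C3–O and C4–O).** The cis-3,4/trans-4,5 pattern is what a syn-dihydroxylation of a C3=C4 alkene anti to an allylic C5 acyloxy group delivers. Cutting here turns two stereocenters into one cis alkene inside the seven-membered ring and lets C5 relay to C3 and C4 in a single event. The forward step must prefer the isolated ring alkene over the two conjugated trisubstituted alkenes, which is why the C9=C10–C11=O enone has to be in place first.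

**29 to 27, 26, 23 + 24, and 21 (C11 oxidation level, C5 ester, C5 carbinol).** The enone is traced back to a C11 silyl ether with an exocyclic C9 methylidene (26 and 27); oxidation and isomerisation erase C11 as a stereocenter once it has done its job. The angelate comes from alcohol 23 and acid 24. Alcohol 23 comes from enone 21 by a CBS reduction: because of the local mirror plane, the substrate offers no bias, so the reagent alone has to decide the configuration at C5.

**21 to 20 to 16 (C7–O removal, C6–C7 bond).** C7 is a carbonyl carbon in the cycloadduct, so the C6–C7 bond is made by an intramolecular aldol addition of an isopropyl ketone enolate (C6) to the cyclobutanone. The resulting tertiary C7 oxygen is removed by radical deoxygenation of xanthate 20. The tether from C2 can only reach C7 from the face anti to the enone bridge, so the C7 configuration is enforced by the ring and needs no reagent control.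

**16 to 15 to 13 + 14 (C4–C5 bond, Z alkene).** The side chain is added after the cycloaddition, for two reasons: a conjugated ynone on C2 would deactivate the alkene toward the ketene, and allylic carbinol centers would compete with the tether for facial control. The ethynyl group of 13 is acylated with 14, and semi-hydrogenation gives the Z-enone, which is needed for ring closure.

**13 to 10 (key disconnection: C1–C7 and C2–C8).** Both cyclobutane bonds are cut in the sense of an intramolecular vinylketene–alkene [2+2] cycloaddition. The precursor is the acyclic dienynoic acid 10, in which the C11 silyloxy group sits on the tether. The forward reaction must give the crossed bicyclo[3.1.1] adduct, transfer the E-alkene geometry to C2, and let the single C11 stereocenter fix C1, C2 and C8.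

**10 to 8, 7, and 2 + 5 (C10–C11 bond).** Acid 10 comes from ester 8, the silyl ether of 7. Alcohol 7 comes from a catalytic asymmetric vinylogous Mukaiyama aldol between enynal 2 (from commercial 1) and silyl dienol ether 5 (from commercial 3). This is the only place before the C5 reduction where an external chiral source is needed.

## Alternatives that were turned down

**Alternative 1:** the textbook cyclobutane disconnection, cutting C1–C7 and C2–C8 as an enone–olefin [2+2] photocycloaddition, run transannularly on the eleven-membered humulatrienone A1. The forward key step is irradiation of A1 to give 33 directly. It was turned down on three grounds. The two alkenes are linked through the three sp2 atoms C11, C10 and C9, so the rule of five favours initial C1–C8 bonding and a fused bicyclo[3.2.0] adduct; E/Z isomerisation and photo-Nazarov closure of the cross-conjugated dienone are further exits. A1 itself, an eleven-membered ring with a conjugated trienone and three contiguous carbinol centers, would cost more steps than the cycloaddition returns. The relay from C3–C5 to the ring fusion would rest on macrocycle conformation alone.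

**Alternative 2:** a chiral-pool route that keeps the bicyclo[3.1.1] core intact: (−)-verbenone A2 is photoisomerised to chrysanthenone A3, whose carbonyl carbon is C7 and whose gem-dimethyl carbon is C2. The forward key step would functionalise the C2 methyl that points toward C7 and then bridge it to C7. It was turned down because A3 is formed with partial loss of optical purity through a reversible ring opening to an achiral vinylketene, and because the only handle near that methyl is an oxygen on C7, whose alkoxy radical would open the cyclobutane by β-scission faster than it abstracts hydrogen. At least two steps without precedent would sit on top of a starting material of uncertain enantiopurity.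

**Alternative 3:** cutting the enone ring last, at C9=C10, by intramolecular aldol condensation of the cis-1,3-diacetylcyclobutane A4. The forward key step is enolisation of one acetyl group and condensation onto the other. It was turned down because the two acetyl groups of A4 are related by the local mirror plane of the bicyclo[4.1.1]octane; only the remote carbinol centers distinguish them, so 33 and its diastereomer A5 should form in comparable amounts. A4 also still contains the 1,3-bridged cyclobutane, so the hard bond-forming problem is only postponed.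

Key step: step 6

Assumptions: compounds 1, 3, 14, 24 and 31 are taken as purchased. The (S,S)-bisphosphoramide in step 3 is assumed to deliver the dienol ether to the Si face of 2; the sense should be checked on the first batch and the enantiomeric catalyst used if it is opposite. Chain locants C1 to C9 of 6–12 become C7, C8, C9, C10, C11, C1, C2, C3, C4 of the tricycle. In bicyclic 13, 15 and 16, C1, C2, C4, C5, C6, C7 correspond to tricycle C1, C11, C9, C8, C7, C2.

## Route

Step 1
Reactants: 1 (2E)-3-methylpent-2-en-4-yn-1-ol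
Product: 2 (2E)-3-methylpent-2-en-4-ynal
Conditions: MnO2 (excess), CH2Cl2, rt; filtered and used as a solution
Reagents that add atoms: none
Why: Allylic oxidation with manganese dioxide stops at the enal and should leave the alkene geometry and the alkyne untouched; 2 is volatile and is not concentrated to dryness.

Step 2
Reactants: 3 methyl 3-methylbut-2-enoate
Product: 5 tert-butyl[(1-methoxy-3-methylbuta-1,3-dien-1-yl)oxy]dimethylsilane, via lithium dienolate 4 (not isolated)
Conditions: LDA, THF, −78 °C; TBSCl, DMPU, −78 °C to rt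
Reagents that add atoms: tert-butyldimethylsilyl chloride, C[Si](C)(Cl)C(C)(C)C
Why: γ-Deprotonation of the senecioate and O-silylation of the dienolate give the silyl dienol ether needed as vinylogous nucleophile; the C1=C2 geometry is without consequence.

Step 3
Reactants: 2 (2E)-3-methylpent-2-en-4-ynal; 5 tert-butyl[(1-methoxy-3-methylbuta-1,3-dien-1-yl)oxy]dimethylsilane
Product: 7 methyl (2E,5S,6E)-5-hydroxy-3,7-dimethylnona-2,6-dien-8-ynoate, via trichlorosilyl ether 6 (not isolated)
Conditions: SiCl4, (S,S)-BINAM-derived bisphosphoramide (5 mol%), iPr2NEt (10 mol%), CH2Cl2, −78 °C; aq NaHCO3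
Reagents that add atoms: none
Why: Catalytic asymmetric vinylogous Mukaiyama aldol with Lewis-base-activated SiCl4; the chiral silyl cation binds the aldehyde and the dienol ether should attack through its γ-carbon at the Si face, setting C5 as S. The 2E enoate (methyl cis to the ester) is expected to predominate.

Step 4
Reactants: 7 methyl (2E,5S,6E)-5-hydroxy-3,7-dimethylnona-2,6-dien-8-ynoate
Product: 8 methyl (2E,5S,6E)-5-{[tert-butyl(dimethyl)silyl]oxy}-3,7-dimethylnona-2,6-dien-8-ynoate
Conditions: TBSCl, imidazole, DMF, rt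
Reagents that add atoms: tert-butyldimethylsilyl chloride, C[Si](C)(Cl)C(C)(C)C
Why: Standard silylation; the bulky silyl ether is the group that will later steer the cycloaddition and it survives all steps up to step 13.

Step 5
Reactants: 8 methyl (2E,5S,6E)-5-{[tert-butyl(dimethyl)silyl]oxy}-3,7-dimethylnona-2,6-dien-8-ynoate
Product: 10 (2E,5S,6E)-5-{[tert-butyl(dimethyl)silyl]oxy}-3,7-dimethylnona-2,6-dien-8-ynoic acid, via lithium carboxylate 9 (not isolated)
Conditions: LiOH·H2O, THF/MeOH/H2O, 40 °C; 1 M HCl to pH 4, 0 °C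
Reagents that add atoms: lithium hydroxide, [Li+].[OH-]
Why: Saponification of the conjugated methyl ester; the secondary TBS ether and the terminal alkyne should tolerate hydroxide and the brief mild acidification.

Step 6
Reactants: 10 (2E,5S,6E)-5-{[tert-butyl(dimethyl)silyl]oxy}-3,7-dimethylnona-2,6-dien-8-ynoic acid
Product: 13 (1R,2S,5R,7R)-2-{[tert-butyl(dimethyl)silyl]oxy}-7-ethynyl-7-methyl-4-methylidenebicyclo[3.1.1]heptan-6-one, via acid chloride 11 (not isolated), via vinylketene 12 (not isolated)
Conditions: 1-chloro-N,N,2-trimethylprop-1-en-1-amine, CH2Cl2, 0 °C to rt; then syringe-pump addition to Et3N, toluene, 110 °C (0.01 M)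
Reagents that add atoms: none
Why: The chloroenamine converts 10 into acid chloride 11 under neutral conditions, and triethylamine removes HCl across the carbonyl and the syn C3 methyl to give vinylketene 12, which adds to the C6=C7 alkene in an asynchronous thermal [2+2] cycloaddition, the reaction type known from the conversion of geranoyl and farnesoyl chlorides into 2-methylidenebicyclo[3.1.1]heptan-6-ones. The ketene carbonyl carbon bonds to the alkene CH, closing the six-membered ring C7–C8–C9–C10–C11–C1 (tricycle locants) in a 6-exo sense, while positive charge builds on the tertiary propargylic carbon, which then closes the four-membered ring onto the ketene α-carbon (C2–C8); the crossed bicyclo[3.1.1] skeleton is therefore expected and not the fused bicyclo[3.2.0] one. C1, C2 and C8 are created together: the addition is suprafacial on the alkene, so the E geometry places the C2 methyl syn and the ethynyl group anti to the three-carbon bridge. The absolute sense comes from the C11 silyloxy stereocenter on the tether: to avoid A(1,3) strain with the methyl group cis to it on the alkene, the C11 hydrogen takes the position next to that methyl and the OTBS group points away from the forming C2 bridge, so the tethered ketene can reach only one alkene face. The selectivities needed are crossed over fused regiochemistry (secured by the trisubstituted alkene and the cumulene electrophile), cycloaddition over ketene dimerisation (slow addition at high dilution), and deprotonation at the syn methyl and not at C4 (the 2E acid chloride holds the methyl cis to the carbonyl).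

Step 7
Reactants: 13 (1R,2S,5R,7R)-2-{[tert-butyl(dimethyl)silyl]oxy}-7-ethynyl-7-methyl-4-methylidenebicyclo[3.1.1]heptan-6-one; 14 2-methylpropanoyl chloride
Product: 15 (1R,2S,5R,7R)-2-{[tert-butyl(dimethyl)silyl]oxy}-7-methyl-4-methylidene-7-(4-methyl-3-oxopent-1-yn-1-yl)bicyclo[3.1.1]heptan-6-one
Conditions: PdCl2(PPh3)2 (2 mol%), CuI (4 mol%), Et3N, THF, rt
Reagents that add atoms: none
Why: Acyl Sonogashira coupling of the terminal alkyne with the acid chloride; no strong base or hard nucleophile meets the strained, non-enolisable cyclobutanone.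

Step 8
Reactants: 15 (1R,2S,5R,7R)-2-{[tert-butyl(dimethyl)silyl]oxy}-7-methyl-4-methylidene-7-(4-methyl-3-oxopent-1-yn-1-yl)bicyclo[3.1.1]heptan-6-one
Product: 16 (1R,2S,5R,7R)-2-{[tert-butyl(dimethyl)silyl]oxy}-7-methyl-4-methylidene-7-[(1Z)-4-methyl-3-oxopent-1-en-1-yl]bicyclo[3.1.1]heptan-6-one
Conditions: H2 (1 atm), Lindlar catalyst, quinoline, EtOAc, 0 °C to rt
Reagents that add atoms: none
Why: Lindlar semi-hydrogenation adds hydrogen syn and should give the Z-enone while leaving the 1,1-disubstituted methylidene and both ketones; the Z geometry is what lets the isopropyl carbon reach the cyclobutanone.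

Step 9
Reactants: 16 (1R,2S,5R,7R)-2-{[tert-butyl(dimethyl)silyl]oxy}-7-methyl-4-methylidene-7-[(1Z)-4-methyl-3-oxopent-1-en-1-yl]bicyclo[3.1.1]heptan-6-one
Product: 20 S-methyl O-[(1R,2R,7R,8R,11S)-11-{[tert-butyl(dimethyl)silyl]oxy}-2,6,6-trimethyl-9-methylidene-5-oxotricyclo[5.4.0.0^{2,8}]undec-3-en-7-yl] carbonodithioate, via lithium dienolate 17 (not isolated), via lithium aldolate 18 (not isolated), via lithium dithiocarbonate 19 (not isolated)
Conditions: LiHMDS, THF, −78 to −40 °C; CS2, −78 to −20 °C; MeI, −20 to 0 °C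
Reagents that add atoms: carbon disulfide, S=C=S; iodomethane, CI
Why: The isopropyl methine is the only enolisable position of 16 (the cyclobutanone α-carbons are bridgeheads and the enone γ-carbon is quaternary), so the dienolate forms regiospecifically and closes C6–C7 by a 7-(enolendo)-exo-trig aldol addition onto the strain-activated cyclobutanone. The anti-oriented tether can reach only one carbonyl face, which fixes C7; the alkoxide is trapped as a xanthate that has no β-hydrogen able to eliminate without forming a bridgehead alkene.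

Step 10
Reactants: 20 S-methyl O-[(1R,2R,7R,8R,11S)-11-{[tert-butyl(dimethyl)silyl]oxy}-2,6,6-trimethyl-9-methylidene-5-oxotricyclo[5.4.0.0^{2,8}]undec-3-en-7-yl] carbonodithioate
Product: 21 (1R,2R,7S,8R,11S)-11-{[tert-butyl(dimethyl)silyl]oxy}-2,6,6-trimethyl-9-methylidenetricyclo[5.4.0.0^{2,8}]undec-3-en-5-one
Conditions: Bu3SnH (0.5 M), AIBN, toluene, 90 °C
Reagents that add atoms: none
Why: Barton–McCombie deoxygenation: the stannyl radical adds to C=S, β-scission gives the tertiary C7 radical, and hydrogen transfer from the tin hydride completes C7–H, whose configuration is dictated by the ring because C6 must stay anti. The cyclobutane bonds lie near the nodal plane of the radical orbital, so ring opening should be slow against hydrogen transfer at high hydride concentration, and enones are reduced only sluggishly under these conditions.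

Step 11
Reactants: 21 (1R,2R,7S,8R,11S)-11-{[tert-butyl(dimethyl)silyl]oxy}-2,6,6-trimethyl-9-methylidenetricyclo[5.4.0.0^{2,8}]undec-3-en-5-one
Product: 23 (1R,2R,5R,7S,8R,11S)-11-{[tert-butyl(dimethyl)silyl]oxy}-2,6,6-trimethyl-9-methylidenetricyclo[5.4.0.0^{2,8}]undec-3-en-5-ol, via catechol borate 22 (not isolated)
Conditions: (S)-Me-CBS (20 mol%), catecholborane, toluene, −78 °C; MeOH, then aq NaHCO3
Reagents that add atoms: none
Why: Corey–Bakshi–Shibata 1,2-reduction under reagent control: the two carbonyl faces are related by the local mirror plane of the core, so the catalyst decides, with quaternary C6 as the large and the C4 alkenyl carbon as the small group, which should give the 5R alcohol. Catecholborane at −78 °C should not hydroborate the methylidene.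

Step 12
Reactants: 23 (1R,2R,5R,7S,8R,11S)-11-{[tert-butyl(dimethyl)silyl]oxy}-2,6,6-trimethyl-9-methylidenetricyclo[5.4.0.0^{2,8}]undec-3-en-5-ol; 24 (2Z)-2-methylbut-2-enoic acid (angelic acid)
Product: 26 (1R,2R,5R,7S,8R,11S)-11-{[tert-butyl(dimethyl)silyl]oxy}-2,6,6-trimethyl-9-methylidenetricyclo[5.4.0.0^{2,8}]undec-3-en-5-yl (2Z)-2-methylbut-2-enoate, via mixed anhydride 25 (not isolated)
Conditions: 24, 2,4,6-trichlorobenzoyl chloride, Et3N, toluene, rt; then 23, 75 °C
Reagents that add atoms: none
Why: Yamaguchi esterification through the mixed anhydride acylates hindered secondary alcohols, and without a nucleophilic catalyst the angelate should keep its Z geometry; the C5 hydroxyl is the only free hydroxyl.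

Step 13
Reactants: 26 (1R,2R,5R,7S,8R,11S)-11-{[tert-butyl(dimethyl)silyl]oxy}-2,6,6-trimethyl-9-methylidenetricyclo[5.4.0.0^{2,8}]undec-3-en-5-yl (2Z)-2-methylbut-2-enoate
Product: 27 (1R,2R,5R,7S,8R,11S)-11-hydroxy-2,6,6-trimethyl-9-methylidenetricyclo[5.4.0.0^{2,8}]undec-3-en-5-yl (2Z)-2-methylbut-2-enoate
Conditions: HF·pyridine, pyridine, THF, 0 °C to rt
Reagents that add atoms: none
Why: Buffered fluoride cleaves the Si–O bond and should leave the angelate and the three alkenes alone.

Step 14
Reactants: 27 (1R,2R,5R,7S,8R,11S)-11-hydroxy-2,6,6-trimethyl-9-methylidenetricyclo[5.4.0.0^{2,8}]undec-3-en-5-yl (2Z)-2-methylbut-2-enoate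
Product: 29 (1R,2R,5R,7S,8R)-2,6,6,9-tetramethyl-11-oxotricyclo[5.4.0.0^{2,8}]undeca-3,9-dien-5-yl (2Z)-2-methylbut-2-enoate, via deconjugated enone 28 (not isolated)
Conditions: Dess–Martin periodinane, NaHCO3, CH2Cl2, 0 °C to rt; then DBU (0.2 equiv), 0 °C
Reagents that add atoms: none
Why: Dess–Martin oxidation gives the β,γ-unsaturated ketone, and brief base treatment moves the exocyclic double bond into conjugation through the C10 dienolate, giving the trisubstituted verbenone-type enone. The relay stereocenter C11 is erased here, and bridgehead C1 cannot enolise.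

Step 15
Reactants: 29 (1R,2R,5R,7S,8R)-2,6,6,9-tetramethyl-11-oxotricyclo[5.4.0.0^{2,8}]undeca-3,9-dien-5-yl (2Z)-2-methylbut-2-enoate
Product: 30 (1R,2R,3S,4S,5S,7S,8R)-3,4-dihydroxy-2,6,6,9-tetramethyl-11-oxotricyclo[5.4.0.0^{2,8}]undec-9-en-5-yl (2Z)-2-methylbut-2-enoate
Conditions: OsO4 (5 mol%), NMO, acetone/H2O, rt
Reagents that add atoms: osmium tetroxide, O=[Os](=O)(=O)=O; 4-methylmorpholine N-oxide, C[N+]1([O-])CCOCC1; water, O
Why: Upjohn syn-dihydroxylation; the isolated cis-disubstituted C3=C4 alkene should react ahead of the two conjugated trisubstituted alkenes. Attack anti to the allylic C5 acyloxy group (Kishi's empirical rule) sets C3 and C4 cis to each other and C4–O trans to C5–O.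

Step 16
Reactants: 30 (1R,2R,3S,4S,5S,7S,8R)-3,4-dihydroxy-2,6,6,9-tetramethyl-11-oxotricyclo[5.4.0.0^{2,8}]undec-9-en-5-yl (2Z)-2-methylbut-2-enoate; 31 (2R)-2-methylbutanoic acid
Product: 33 (1R,2R,3S,4S,5S,7S,8R)-3-hydroxy-2,6,6,9-tetramethyl-4-{[(2R)-2-methylbutanoyl]oxy}-11-oxotricyclo[5.4.0.0^{2,8}]undec-9-en-5-yl (2Z)-2-methylbut-2-enoate, via O-acylisourea 32 (not isolated)
Conditions: 31 (1.05 equiv), DCC, DMAP (10 mol%), CH2Cl2, −20 °C
Reagents that add atoms: none
Why: Steglich esterification; the C4 hydroxyl sits between two methine carbons and is the more acidic (β-acyloxy), whereas the C3 hydroxyl is next to quaternary C2, so a single acylation at low temperature should go to C4. The low temperature and the small amount of DMAP limit racemisation of the acyl α-center.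

## Compound list

1 | (2E)-3-methylpent-2-en-4-yn-1-ol | OC/C=C(\C)C#C | starting material
2 | (2E)-3-methylpent-2-en-4-ynal | O=C/C=C(\C)C#C | intermediate
3 | methyl 3-methylbut-2-enoate | COC(=O)C=C(C)C | starting material
4 | lithium 1-methoxy-3-methylbuta-1,3-dien-1-olate | [Li+].COC([O-])=CC(C)=C | intermediate
5 | tert-butyl[(1-methoxy-3-methylbuta-1,3-dien-1-yl)oxy]dimethylsilane | COC(O[Si](C)(C)C(C)(C)C)=CC(C)=C | intermediate
6 | methyl (2E,5S,6E)-3,7-dimethyl-5-[(trichlorosilyl)oxy]nona-2,6-dien-8-ynoate | COC(=O)/C=C(\C)C[C@H](O[Si](Cl)(Cl)Cl)/C=C(\C)C#C | intermediate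
7 | methyl (2E,5S,6E)-5-hydroxy-3,7-dimethylnona-2,6-dien-8-ynoate | COC(=O)/C=C(\C)C[C@H](O)/C=C(\C)C#C | intermediate
8 | methyl (2E,5S,6E)-5-{[tert-butyl(dimethyl)silyl]oxy}-3,7-dimethylnona-2,6-dien-8-ynoate | COC(=O)/C=C(\C)C[C@H](O[Si](C)(C)C(C)(C)C)/C=C(\C)C#C | intermediate
9 | lithium (2E,5S,6E)-5-{[tert-butyl(dimethyl)silyl]oxy}-3,7-dimethylnona-2,6-dien-8-ynoate | [Li+].[O-]C(=O)/C=C(\C)C[C@H](O[Si](C)(C)C(C)(C)C)/C=C(\C)C#C | intermediate
10 | (2E,5S,6E)-5-{[tert-butyl(dimethyl)silyl]oxy}-3,7-dimethylnona-2,6-dien-8-ynoic acid | OC(=O)/C=C(\C)C[C@H](O[Si](C)(C)C(C)(C)C)/C=C(\C)C#C | intermediate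
11 | (2E,5S,6E)-5-{[tert-butyl(dimethyl)silyl]oxy}-3,7-dimethylnona-2,6-dien-8-ynoyl chloride | ClC(=O)/C=C(\C)C[C@H](O[Si](C)(C)C(C)(C)C)/C=C(\C)C#C | intermediate
12 | (5S,6E)-5-{[tert-butyl(dimethyl)silyl]oxy}-7-methyl-3-methylidenenona-1,6-dien-8-yn-1-one (vinylketene) | O=C=CC(=C)C[C@H](O[Si](C)(C)C(C)(C)C)/C=C(\C)C#C | intermediate
13 | (1R,2S,5R,7R)-2-{[tert-butyl(dimethyl)silyl]oxy}-7-ethynyl-7-methyl-4-methylidenebicyclo[3.1.1]heptan-6-one (ethynyl anti, methyl syn to the C2–C4 bridge; OTBS on the side of the carbonyl bridge) | C#C[C@@]1(C)[C@@H]2[C@@H](O[Si](C)(C)C(C)(C)C)CC(=C)[C@H]1C2=O | intermediate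
14 | 2-methylpropanoyl chloride | CC(C)C(Cl)=O | starting material
15 | (1R,2S,5R,7R)-2-{[tert-butyl(dimethyl)silyl]oxy}-7-methyl-4-methylidene-7-(4-methyl-3-oxopent-1-yn-1-yl)bicyclo[3.1.1]heptan-6-one | CC(C)C(=O)C#C[C@@]1(C)[C@@H]2[C@@H](O[Si](C)(C)C(C)(C)C)CC(=C)[C@H]1C2=O | intermediate
16 | (1R,2S,5R,7R)-2-{[tert-butyl(dimethyl)silyl]oxy}-7-methyl-4-methylidene-7-[(1Z)-4-methyl-3-oxopent-1-en-1-yl]bicyclo[3.1.1]heptan-6-one | CC(C)C(=O)/C=C\[C@@]1(C)[C@@H]2[C@@H](O[Si](C)(C)C(C)(C)C)CC(=C)[C@H]1C2=O | intermediate
17 | lithium dienolate of 16 (enolate carbon = the former isopropyl methine) | CC(C)=C([O-])/C=C\[C@@]1(C)[C@@H]2[C@@H](O[Si](C)(C)C(C)(C)C)CC(=C)[C@H]1C2=O.[Li+] | intermediate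
18 | lithium (1R,2R,7R,8R,11S)-11-{[tert-butyl(dimethyl)silyl]oxy}-2,6,6-trimethyl-9-methylidene-5-oxotricyclo[5.4.0.0^{2,8}]undec-3-en-7-olate | O=C1C=C[C@@]2(C)[C@@H]3[C@@H](O[Si](C)(C)C(C)(C)C)CC(=C)[C@H]2[C@]3([O-])C1(C)C.[Li+] | intermediate
19 | lithium O-[(1R,2R,7R,8R,11S)-11-{[tert-butyl(dimethyl)silyl]oxy}-2,6,6-trimethyl-9-methylidene-5-oxotricyclo[5.4.0.0^{2,8}]undec-3-en-7-yl] carbonodithioate | O=C1C=C[C@@]2(C)[C@@H]3[C@@H](O[Si](C)(C)C(C)(C)C)CC(=C)[C@H]2[C@]3(OC(=S)[S-])C1(C)C.[Li+] | intermediate
20 | S-methyl O-[(1R,2R,7R,8R,11S)-11-{[tert-butyl(dimethyl)silyl]oxy}-2,6,6-trimethyl-9-methylidene-5-oxotricyclo[5.4.0.0^{2,8}]undec-3-en-7-yl] carbonodithioate | O=C1C=C[C@@]2(C)[C@@H]3[C@@H](O[Si](C)(C)C(C)(C)C)CC(=C)[C@H]2[C@]3(OC(=S)SC)C1(C)C | intermediate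
21 | (1R,2R,7S,8R,11S)-11-{[tert-butyl(dimethyl)silyl]oxy}-2,6,6-trimethyl-9-methylidenetricyclo[5.4.0.0^{2,8}]undec-3-en-5-one | O=C1C=C[C@@]2(C)[C@@H]3[C@@H](O[Si](C)(C)C(C)(C)C)CC(=C)[C@H]2[C@@H]3C1(C)C | intermediate
22 | 2-{[(1R,2R,5R,7S,8R,11S)-11-{[tert-butyl(dimethyl)silyl]oxy}-2,6,6-trimethyl-9-methylidenetricyclo[5.4.0.0^{2,8}]undec-3-en-5-yl]oxy}-1,3,2-benzodioxaborole | B1(O[C@@H]2C=C[C@@]3(C)[C@@H]4[C@@H](O[Si](C)(C)C(C)(C)C)CC(=C)[C@H]3[C@@H]4C2(C)C)Oc5ccccc5O1 | intermediate
23 | (1R,2R,5R,7S,8R,11S)-11-{[tert-butyl(dimethyl)silyl]oxy}-2,6,6-trimethyl-9-methylidenetricyclo[5.4.0.0^{2,8}]undec-3-en-5-ol | O[C@@H]1C=C[C@@]2(C)[C@@H]3[C@@H](O[Si](C)(C)C(C)(C)C)CC(=C)[C@H]2[C@@H]3C1(C)C | intermediate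
24 | (2Z)-2-methylbut-2-enoic acid (angelic acid) | C/C=C(/C)C(=O)O | starting material
25 | (2Z)-2-methylbut-2-enoic 2,4,6-trichlorobenzoic anhydride | C/C=C(/C)C(=O)OC(=O)c1c(Cl)cc(Cl)cc1Cl | intermediate
26 | (1R,2R,5R,7S,8R,11S)-11-{[tert-butyl(dimethyl)silyl]oxy}-2,6,6-trimethyl-9-methylidenetricyclo[5.4.0.0^{2,8}]undec-3-en-5-yl (2Z)-2-methylbut-2-enoate | C/C=C(/C)C(=O)O[C@@H]1C=C[C@@]2(C)[C@@H]3[C@@H](O[Si](C)(C)C(C)(C)C)CC(=C)[C@H]2[C@@H]3C1(C)C | intermediate
27 | (1R,2R,5R,7S,8R,11S)-11-hydroxy-2,6,6-trimethyl-9-methylidenetricyclo[5.4.0.0^{2,8}]undec-3-en-5-yl (2Z)-2-methylbut-2-enoate | C/C=C(/C)C(=O)O[C@@H]1C=C[C@@]2(C)[C@@H]3[C@@H](O)CC(=C)[C@H]2[C@@H]3C1(C)C | intermediate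
28 | (1R,2R,5R,7S,8R)-2,6,6-trimethyl-9-methylidene-11-oxotricyclo[5.4.0.0^{2,8}]undec-3-en-5-yl (2Z)-2-methylbut-2-enoate | C/C=C(/C)C(=O)O[C@@H]1C=C[C@@]2(C)[C@@H]3C(=O)CC(=C)[C@H]2[C@@H]3C1(C)C | intermediate
29 | (1R,2R,5R,7S,8R)-2,6,6,9-tetramethyl-11-oxotricyclo[5.4.0.0^{2,8}]undeca-3,9-dien-5-yl (2Z)-2-methylbut-2-enoate | C/C=C(/C)C(=O)O[C@@H]1C=C[C@@]2(C)[C@@H]3C(=O)C=C(C)[C@H]2[C@@H]3C1(C)C | intermediate
30 | (1R,2R,3S,4S,5S,7S,8R)-3,4-dihydroxy-2,6,6,9-tetramethyl-11-oxotricyclo[5.4.0.0^{2,8}]undec-9-en-5-yl (2Z)-2-methylbut-2-enoate | C/C=C(/C)C(=O)O[C@@H]1[C@@H](O)[C@@H](O)[C@@]2(C)[C@@H]3C(=O)C=C(C)[C@H]2[C@@H]3C1(C)C | intermediate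
31 | (2R)-2-methylbutanoic acid | CC[C@@H](C)C(=O)O | starting material
32 | N,N'-dicyclohexyl-O-[(2R)-2-methylbutanoyl]isourea | CC[C@@H](C)C(=O)OC(=NC1CCCCC1)NC1CCCCC1 | intermediate
33 | (1R,2R,3S,4S,5S,7S,8R)-3-hydroxy-2,6,6,9-tetramethyl-4-{[(2R)-2-methylbutanoyl]oxy}-11-oxotricyclo[5.4.0.0^{2,8}]undec-9-en-5-yl (2Z)-2-methylbut-2-enoate (CNP0206166.1) | C/C=C(/C)C(=O)O[C@@H]1[C@@H](OC(=O)[C@H](C)CC)[C@@H](O)[C@@]2(C)[C@@H]3C(=O)C=C(C)[C@H]2[C@@H]3C1(C)C | target

## Step count and least certain steps

Total step count: 16. Longest linear sequence: 15 steps (1, 2, 7, 8, 10, 13, 15, 16, 20, 21, 23, 26, 27, 29, 30, 33; steps 1 and 3–16). Step 2 is a one-step side branch.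

**Step 6 (key step).** Three things may go wrong. The enyne alkene may be too weak a nucleophile, so that ketene dimerisation wins. The silyloxy group may fail to hold the A(1,3)-controlled conformation, giving poor facial selectivity. Isomerisation to the 2Z acid chloride may be followed by deprotonation at C4 or by lactonisation with loss of the silyl group. Fallback, from 10 back to 13: the acid is coupled with pyrrolidine to give amide 1-[(2E,5S,6E)-5-{[tert-butyl(dimethyl)silyl]oxy}-3,7-dimethylnona-2,6-dien-8-ynoyl]pyrrolidine F1. Treatment with triflic anhydride and 2,4,6-collidine in hot 1,2-dichloroethane generates the more electrophilic vinylketeniminium ion, which should undergo the same crossed [2+2] at lower temperature and give the cyclobutaniminium triflate F2. Aqueous bicarbonate hydrolysis of F2 returns to 13.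

**Step 9.** The hindered lithium aldolate may revert by retro-aldol cleavage, or the 2-alkenylcyclobutanolate may fragment at C7–C8 before it is trapped. Fallback, from 16 back to 21, avoiding a free alkoxide: 16 is converted with TMSOTf and Et3N into the silyl dienol ether F3, which is cyclised by a TiCl4-mediated intramolecular Mukaiyama aldol addition to the β-hydroxy ketone F4. F4 is acylated with methyl chlorooxoacetate and DMAP to the methyl oxalate F5, which is reduced with tributyltin hydride and AIBN to 21.

**Step 10.** The C7 radical may open the cyclobutane by β-scission of C1–C2 toward an enone-stabilised allylic radical, or the enone may undergo conjugate reduction. Fallback, from 20 back to 21, taking the C3=C4 bond out of play during the radical step: thiophenol and Et3N add to the enone of 20 to give the C3 phenylsulfanyl ketone xanthate F6 (mixture at C3). Tin hydride reduction then gives the deoxygenated sulfide F7, periodate oxidation gives the sulfoxide F8, and gentle heating eliminates benzenesulfenic acid to regenerate the ring alkene and arrive at 21.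

**Step 11.** The quaternary C6 and the alkenyl C4 may compete for the large-group role in the oxazaborolidine complex, giving poor or reversed facial selection and hence the C5 epimer. Fallback, from 21 back to 23, replacing reagent control by separation and recycling: Luche reduction (NaBH4, CeCl3) gives 23 together with its C5 epimer, (1R,2R,5S,7S,8R,11S)-11-{[tert-butyl(dimethyl)silyl]oxy}-2,6,6-trimethyl-9-methylidenetricyclo[5.4.0.0^{2,8}]undec-3-en-5-ol F9. The two are diastereomers and separable by chromatography; F9 is oxidised back to 21 with Dess–Martin periodinane and resubmitted.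

**Step 16.** Acylation may occur at the C3 hydroxyl or twice, and the new ester or the angelate may migrate between neighbouring oxygens. Fallback, from 30 back to 33, activating one oxygen through a tin acetal: 30 is heated with dibutyltin oxide to give the 3,4-O-dibutylstannylene acetal F10, in which the less hindered C4 oxygen is the nucleophilic one. F10 is treated at low temperature with (2R)-2-methylbutanoyl chloride F11, made from 31 with oxalyl chloride, to give 33 without an amine base.

## Further compounds

F1 | step 6 | 1-[(2E,5S,6E)-5-{[tert-butyl(dimethyl)silyl]oxy}-3,7-dimethylnona-2,6-dien-8-ynoyl]pyrrolidine | O=C(/C=C(\C)C[C@H](O[Si](C)(C)C(C)(C)C)/C=C(\C)C#C)N1CCCC1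
F2 | step 6 | 1-[(1S,2S,5R,7R)-2-{[tert-butyl(dimethyl)silyl]oxy}-7-ethynyl-7-methyl-4-methylidenebicyclo[3.1.1]heptan-6-ylidene]pyrrolidinium trifluoromethanesulfonate | C#C[C@@]1(C)[C@@H]2[C@@H](O[Si](C)(C)C(C)(C)C)CC(=C)[C@H]1C2=[N+]3CCCC3.[O-]S(=O)(=O)C(F)(F)F
F3 | step 9 | trimethylsilyl dienol ether of 16 | CC(C)=C(O[Si](C)(C)C)/C=C\[C@@]1(C)[C@@H]2[C@@H](O[Si](C)(C)C(C)(C)C)CC(=C)[C@H]1C2=O
F4 | step 9 | (1R,2R,7R,8R,11S)-11-{[tert-butyl(dimethyl)silyl]oxy}-7-hydroxy-2,6,6-trimethyl-9-methylidenetricyclo[5.4.0.0^{2,8}]undec-3-en-5-one | O=C1C=C[C@@]2(C)[C@@H]3[C@@H](O[Si](C)(C)C(C)(C)C)CC(=C)[C@H]2[C@]3(O)C1(C)C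
F5 | step 9 | methyl (1R,2R,7R,8R,11S)-11-{[tert-butyl(dimethyl)silyl]oxy}-2,6,6-trimethyl-9-methylidene-5-oxotricyclo[5.4.0.0^{2,8}]undec-3-en-7-yl oxalate | O=C1C=C[C@@]2(C)[C@@H]3[C@@H](O[Si](C)(C)C(C)(C)C)CC(=C)[C@H]2[C@]3(OC(=O)C(=O)OC)C1(C)C
F6 | step 10 | C3 phenylsulfanyl adduct of xanthate 20 (mixture at C3) | O=C1CC(Sc4ccccc4)[C@@]2(C)[C@@H]3[C@@H](O[Si](C)(C)C(C)(C)C)CC(=C)[C@H]2[C@]3(OC(=S)SC)C1(C)C
F7 | step 10 | C3 phenylsulfanyl ketone after deoxygenation at C7 (mixture at C3) | O=C1CC(Sc4ccccc4)[C@@]2(C)[C@@H]3[C@@H](O[Si](C)(C)C(C)(C)C)CC(=C)[C@H]2[C@@H]3C1(C)C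
F8 | step 10 | C3 phenylsulfinyl ketone (mixture at C3 and sulfur) | O=C1CC(S(=O)c4ccccc4)[C@@]2(C)[C@@H]3[C@@H](O[Si](C)(C)C(C)(C)C)CC(=C)[C@H]2[C@@H]3C1(C)C
F9 | step 11 | (1R,2R,5S,7S,8R,11S)-11-{[tert-butyl(dimethyl)silyl]oxy}-2,6,6-trimethyl-9-methylidenetricyclo[5.4.0.0^{2,8}]undec-3-en-5-ol | O[C@H]1C=C[C@@]2(C)[C@@H]3[C@@H](O[Si](C)(C)C(C)(C)C)CC(=C)[C@H]2[C@@H]3C1(C)C
F10 | step 16 | 3,4-O-dibutylstannylene acetal of diol 30 | C/C=C(/C)C(=O)O[C@@H]1[C@H]2O[Sn](CCCC)(CCCC)O[C@H]2[C@@]3(C)[C@@H]4C(=O)C=C(C)[C@H]3[C@@H]4C1(C)C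
F11 | step 16 | (2R)-2-methylbutanoyl chloride | CC[C@@H](C)C(Cl)=O
A1 | alternative 1 | eleven-membered humulatrienone carrying the three oxygen functions of the target (C1=C2 E, C9=C10 Z, C7=C8 E) | C/C=C(/C)C(=O)O[C@@H]1[C@@H](OC(=O)[C@H](C)CC)[C@@H](O)/C(C)=C/C(=O)/C=C(C)\C=C\C1(C)C
A2 | alternative 2 | (1S,5S)-(−)-verbenone | CC1(C)[C@@H]2C[C@H]1C(C)=CC2=O
A3 | alternative 2 | (1R,5S)-chrysanthenone | CC1(C)[C@@H]2CC=C(C)[C@H]1C2=O
A4 | alternative 3 | cis-1,3-diacetylcyclobutane on the bicyclo[4.1.1]octane core, carrying the three oxygen functions of the target | C/C=C(/C)C(=O)O[C@@H]1[C@@H](OC(=O)[C@H](C)CC)[C@@H](O)[C@@]2(C)[C@H](C(C)=O)[C@H]([C@@H]2C(C)=O)C1(C)C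
A5 | alternative 3 | diastereomer of 33 with the enone carbonyl attached to C8 and the methyl-bearing alkene carbon attached to C1 | C/C=C(/C)C(=O)O[C@@H]1[C@@H](OC(=O)[C@H](C)CC)[C@@H](O)[C@@]2(C)[C@@H]3C(C)=CC(=O)[C@H]2[C@@H]3C1(C)C
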